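Assumption: the stereocentre is read from the SMILES as (S) and the chain alkene next to it as E; all numbered starting materials are taken as catalogue compounds.

**Retrosynthetic overview**
- The target is unmasked last by one Pd(0) step that removes a sacrificial allyl ester on C3 (with loss of CO2) and the two phenol allyl ethers.
- Key disconnection C3–C4 (aryl ketone): crossed Claisen condensation of the ester enolate of an (S)-2-alkylsuccinic acid 4-allyl ester (as its dianion) with non-enolisable allyl 2,5-bis(allyloxy)benzoate.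
- The stereocentre comes from Evans alkylation of the (R)-4-benzyloxazolidinone imide of (5E)-6,10-dimethylundeca-5,9-dienoic acid with allyl bromoacetate, then LiOOH cleavage.
- The C13 acid comes from geranyl bromide and a three-carbon acetal Grignard reagent (Cu catalysis), then hydrolysis and Pinnick oxidation.
- No ring is built: the arene is bought as gentisic acid and the oxazolidinone is a recovered auxiliary.

**Route**

Step 1
Reactants: 1 geranyl bromide [(2E)-1-bromo-3,7-dimethylocta-2,6-diene]; 2 2-(2-bromoethyl)-1,3-dioxolane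
Product: 4 2-[(4E)-5,9-dimethyldeca-4,8-dien-1-yl]-1,3-dioxolane, via dioxolanylethylmagnesium bromide 3 (not isolated)
Conditions: 2, Mg, THF, 25–30 °C; then added slowly to 1, Li2CuCl4 (3 mol %), THF, −20 → 0 °C
Reagents that add atoms: 2-(2-bromoethyl)-1,3-dioxolane (2), BrCCC1OCCO1; magnesium, [Mg] (held only in 3)
Why: Kochi-type copper-catalysed Grignard cross-coupling, in which the cuprate formed under slow addition in THF substitutes the primary allylic bromide at the α-carbon (SN2) with retention of the E alkene; no stereocentre is formed.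

Step 2
Reactants: 4 2-[(4E)-5,9-dimethyldeca-4,8-dien-1-yl]-1,3-dioxolane
Product: 5 (5E)-6,10-dimethylundeca-5,9-dienal
Conditions: 1 M aq. HCl, THF, rt
Reagents that add atoms: water, O
Why: Acid-catalysed acetal hydrolysis, which in dilute aqueous acid at room temperature is much faster than hydration or cyclisation of the two trisubstituted alkenes.

Step 3
Reactants: 5 (5E)-6,10-dimethylundeca-5,9-dienal
Product: 6 (5E)-6,10-dimethylundeca-5,9-dienoic acid
Conditions: NaClO2, NaH2PO4, 2-methyl-2-butene (excess), t-BuOH/H2O, 0 °C → rt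
Reagents that add atoms: sodium chlorite, [Na+].[O-]Cl=O
Why: Pinnick oxidation touches only the aldehyde, and the excess 2-methyl-2-butene traps the HOCl by-product before it can attack the chain alkenes.

Step 4
Reactants: 6 (5E)-6,10-dimethylundeca-5,9-dienoic acid; 7 (4R)-4-benzyl-1,3-oxazolidin-2-one
Product: 9 (4R)-4-benzyl-3-[(5E)-6,10-dimethylundeca-5,9-dienoyl]-1,3-oxazolidin-2-one, via mixed pivalic anhydride 8 (not isolated)
Conditions: PivCl, Et3N, THF, −20 °C; then 7, LiCl, −20 °C → rt
Reagents that add atoms: (4R)-4-benzyl-1,3-oxazolidin-2-one (7), O=C1N[C@H](Cc2ccccc2)CO1; pivaloyl chloride, CC(C)(C)C(Cl)=O (held only in 8)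
Why: N-acylation of the oxazolidinone through a mixed anhydride, where the LiCl-activated auxiliary attacks the unhindered acyl group and not the pivaloyl carbonyl.

Step 5
Reactants: 9 (4R)-4-benzyl-3-[(5E)-6,10-dimethylundeca-5,9-dienoyl]-1,3-oxazolidin-2-one; 10 allyl bromoacetate
Product: 12 allyl (3S,6E)-3-{[(4R)-4-benzyl-2-oxo-1,3-oxazolidin-3-yl]carbonyl}-7,11-dimethyldodeca-6,10-dienoate, via sodium Z-enolate 11 (not isolated)
Conditions: NaHMDS, THF, −78 °C; then 10 (3 equiv), −78 → −40 °C
Reagents that add atoms: allyl bromoacetate (10), C=CCOC(=O)CBr; NaHMDS, C[Si](C)(C)[N-][Si](C)(C)C.[Na+] (Na held only in 11)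
Why: Evans asymmetric alkylation, in which the chelated Z-enolate is attacked by the reactive α-bromo ester on the face opposite the C4 benzyl group, so the (R)-auxiliary sets the new α-carbon as (S) (dr typically >95:5, minor isomer removed by chromatography).

Step 6
Reactants: 12 allyl (3S,6E)-3-{[(4R)-4-benzyl-2-oxo-1,3-oxazolidin-3-yl]carbonyl}-7,11-dimethyldodeca-6,10-dienoate
Product: 14 (2S,5E)-2-[2-(allyloxy)-2-oxoethyl]-6,10-dimethylundeca-5,9-dienoic acid, via lithium percarboxylate 13 (not isolated)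
Conditions: LiOH·H2O (1.6 equiv), 30% H2O2 (4 equiv), THF/H2O 3:1, 0 °C; then aq. Na2SO3; 1 M HCl to pH 3
Reagents that add atoms: hydrogen peroxide, OO; lithium hydroxide, [Li+].[OH-] (Li held only in 13)
Why: Evans hydroperoxide cleavage, where HOO⁻ attacks the activated exocyclic imide carbonyl far faster than the primary allyl ester and without epimerising the α-centre, and sulfite then reduces the peracid to the acid.

Step 7
Reactants: 15 2,5-dihydroxybenzoic acid (gentisic acid); 16 allyl bromide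
Product: 17 allyl 2,5-bis(allyloxy)benzoate
Conditions: allyl bromide (3.5 equiv), K2CO3, DMF, 60 °C, N2
Reagents that add atoms: allyl bromide (16), C=CCBr
Why: Williamson-type O-alkylation of the carboxylate and both phenoxides gives a non-enolisable ester whose leaving alkoxide matches the allyl ester of 14, so no ester scrambling can occur later.

Step 8
Reactants: 14 (2S,5E)-2-[2-(allyloxy)-2-oxoethyl]-6,10-dimethylundeca-5,9-dienoic acid; 17 allyl 2,5-bis(allyloxy)benzoate
Product: 19 (2S,5E)-2-{1-(allyloxy)-3-[2,5-bis(allyloxy)phenyl]-1,3-dioxopropan-2-yl}-6,10-dimethylundeca-5,9-dienoic acid (epimer mixture at the keto ester carbon), via dilithium dianion 18 (not isolated)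
Conditions: LDA (3.2 equiv), THF, −78 °C, 1 h; then 17 (1.2 equiv), −78 → −20 °C; cold 1 M HCl
Reagents that add atoms: allyl 2,5-bis(allyloxy)benzoate (17), C=CCOC(=O)c1cc(OCC=C)ccc1OCC=C; LDA, CC(C)[N-]C(C)C.[Li+] (Li held only in 18)
Why: Crossed Claisen condensation, in which LDA forms the carboxylate/ester-enolate dianion (only the CH2 next to the ester is deprotonated, so the (S)-centre next to the carboxylate is untouched), the enolate acylates at the aryl ester to form the C3–C4 bond, and the third equivalent of base traps the β-keto ester as its enolate; the new C3 centre is an irrelevant epimer mixture that is lost in step 9.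

Step 9
Reactants: 19 (2S,5E)-2-{1-(allyloxy)-3-[2,5-bis(allyloxy)phenyl]-1,3-dioxopropan-2-yl}-6,10-dimethylundeca-5,9-dienoic acid
Product: 22 (2S,5E)-2-[2-(2,5-dihydroxyphenyl)-2-oxoethyl]-6,10-dimethylundeca-5,9-dienoic acid, via β-keto diacid 20 (not isolated), via bis(allyl ether) keto acid 21 (not isolated)
Conditions: Pd(PPh3)4 (5 mol %), morpholine (10 equiv), degassed THF, rt → 45 °C; 1 M HCl work-up
Reagents that add atoms: none
Why: Tsuji–Trost deallylation with morpholine as allyl scavenger cleaves the allyl ester first, the resulting β-keto acid decarboxylates, and the two aryl allyl ethers are then cleaved, all under near-neutral conditions that spare the 1,5-diene, the hydroquinone and the α-stereocentre.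

**Compound list**
1 | geranyl bromide, (2E)-1-bromo-3,7-dimethylocta-2,6-diene | CC(C)=CCC/C(C)=C/CBr | starting material
2 | 2-(2-bromoethyl)-1,3-dioxolane | BrCCC1OCCO1 | starting material
3 | [2-(1,3-dioxolan-2-yl)ethyl]magnesium bromide | Br[Mg]CCC1OCCO1 | intermediate
4 | 2-[(4E)-5,9-dimethyldeca-4,8-dien-1-yl]-1,3-dioxolane | CC(C)=CCC/C(C)=C/CCCC1OCCO1 | intermediate
5 | (5E)-6,10-dimethylundeca-5,9-dienal | CC(C)=CCC/C(C)=C/CCCC=O | intermediate
6 | (5E)-6,10-dimethylundeca-5,9-dienoic acid | CC(C)=CCC/C(C)=C/CCCC(=O)O | intermediate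
7 | (4R)-4-benzyl-1,3-oxazolidin-2-one | O=C1N[C@H](Cc2ccccc2)CO1 | starting material
8 | (5E)-6,10-dimethylundeca-5,9-dienoic pivalic anhydride | CC(C)=CCC/C(C)=C/CCCC(=O)OC(=O)C(C)(C)C | intermediate
9 | (4R)-4-benzyl-3-[(5E)-6,10-dimethylundeca-5,9-dienoyl]-1,3-oxazolidin-2-one | CC(C)=CCC/C(C)=C/CCCC(=O)N1[C@H](Cc2ccccc2)COC1=O | intermediate
10 | allyl bromoacetate (prop-2-en-1-yl 2-bromoacetate) | C=CCOC(=O)CBr | starting material
11 | sodium (Z)-enolate of 9 | CC(C)=CCC/C(C)=C/CC/C=C(\[O-])N1[C@H](Cc2ccccc2)COC1=O.[Na+] | intermediate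
12 | allyl (3S,6E)-3-{[(4R)-4-benzyl-2-oxo-1,3-oxazolidin-3-yl]carbonyl}-7,11-dimethyldodeca-6,10-dienoate | CC(C)=CCC/C(C)=C/CC[C@@H](CC(=O)OCC=C)C(=O)N1[C@H](Cc2ccccc2)COC1=O | intermediate
13 | lithium (2S,5E)-2-[2-(allyloxy)-2-oxoethyl]-6,10-dimethylundeca-5,9-dieneperoxoate | CC(C)=CCC/C(C)=C/CC[C@@H](CC(=O)OCC=C)C(=O)O[O-].[Li+] | intermediate
14 | (2S,5E)-2-[2-(allyloxy)-2-oxoethyl]-6,10-dimethylundeca-5,9-dienoic acid | CC(C)=CCC/C(C)=C/CC[C@@H](CC(=O)OCC=C)C(=O)O | intermediate
15 | 2,5-dihydroxybenzoic acid (gentisic acid) | O=C(O)c1cc(O)ccc1O | starting material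
16 | allyl bromide | C=CCBr | starting material
17 | allyl 2,5-bis(allyloxy)benzoate | C=CCOC(=O)c1cc(OCC=C)ccc1OCC=C | intermediate
18 | dilithium carboxylate/ester enolate of 14 | CC(C)=CCC/C(C)=C/CC[C@@H](C=C([O-])OCC=C)C(=O)[O-].[Li+].[Li+] | intermediate
19 | (2S,5E)-2-{1-(allyloxy)-3-[2,5-bis(allyloxy)phenyl]-1,3-dioxopropan-2-yl}-6,10-dimethylundeca-5,9-dienoic acid (epimer mixture at the keto ester carbon) | CC(C)=CCC/C(C)=C/CC[C@@H](C(C(=O)OCC=C)C(=O)c1cc(OCC=C)ccc1OCC=C)C(=O)O | intermediate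
20 | (2S,5E)-2-{2-[2,5-bis(allyloxy)phenyl]-1-carboxy-2-oxoethyl}-6,10-dimethylundeca-5,9-dienoic acid | CC(C)=CCC/C(C)=C/CC[C@@H](C(C(=O)O)C(=O)c1cc(OCC=C)ccc1OCC=C)C(=O)O | intermediate
21 | (2S,5E)-2-{2-[2,5-bis(allyloxy)phenyl]-2-oxoethyl}-6,10-dimethylundeca-5,9-dienoic acid | CC(C)=CCC/C(C)=C/CC[C@@H](CC(=O)c1cc(OCC=C)ccc1OCC=C)C(=O)O | intermediate
22 | (2S,5E)-2-[2-(2,5-dihydroxyphenyl)-2-oxoethyl]-6,10-dimethylundeca-5,9-dienoic acid | CC(C)=CCC/C(C)=C/CC[C@@H](CC(=O)c1cc(O)ccc1O)C(=O)O | target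

**Step count and risk**
Total steps: 9. Longest linear sequence: 8 steps (steps 1–6, 8, 9 from geranyl bromide); step 7 is a one-step side branch.

The three steps most likely to fail are steps 1, 8 and 9.

Step 1 (copper-catalysed allylic coupling) can give some SN2′ (linalyl-type) product, lose E purity, or suffer from decomposition of the acetal Grignard reagent. The fallback sets out from 1 and replaces the organometallic coupling by a sulfone alkylation. Commercial 2-[2-(phenylsulfonyl)ethyl]-1,3-dioxolane is deprotonated (n-BuLi, THF, −78 °C) to its α-lithio sulfone F1. This displaces bromide from 1 in a clean SN2 reaction to give the sulfone acetal 2-[(4E)-5,9-dimethyl-2-(phenylsulfonyl)deca-4,8-dien-1-yl]-1,3-dioxolane F2. Reductive desulfonylation (6% Na/Hg, Na2HPO4, MeOH, −20 °C) comes back to the route at 4.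

Step 8 (Claisen condensation of the dianion) can stall because the electron-rich aryl ester is a modest electrophile, and the allyl ester enolate may start Ireland–Claisen rearrangement if warmed. The fallback sets out from 9 and forms the C2–C3 bond by auxiliary-controlled alkylation instead. 2′,5′-Dihydroxyacetophenone is bis-allylated (allyl bromide, K2CO3, DMF) to 1-[2,5-bis(allyloxy)phenyl]ethan-1-one F3 and α-brominated (PhNMe3Br3, THF, 0 °C) to the phenacyl bromide 1-[2,5-bis(allyloxy)phenyl]-2-bromoethan-1-one F4. The sodium enolate 11 of 9 is alkylated with it at −78 °C, with the same facial bias as in step 5, to the γ-keto imide F5. LiOH/H2O2 cleavage through the lithium percarboxylate F6, then sulfite, gives 21, where the route is rejoined for the ether cleavage of step 9.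

Step 9 (one-pot Pd deallylation and decarboxylation) can give C-allylated ketone during decarboxylation or stop at partly deallylated hydroquinone. The fallback sets out from 15 and 14 and separates decarboxylation from phenol unmasking by using silyl ethers. Gentisic acid 15 is esterified at the carboxylate only (allyl bromide, KHCO3, DMF) to allyl 2,5-dihydroxybenzoate F7 and silylated (TBSCl, imidazole, DMF) to allyl 2,5-bis(tert-butyldimethylsilyloxy)benzoate F8. Claisen condensation with dianion 18 (from 14) as in step 8 gives the silyl-protected β-keto ester F9. Pd(PPh3)4/morpholine then has only the one allyl ester to cleave, and the β-keto diacid F10 so formed decarboxylates to the bis-silyl keto acid F11. TBAF buffered with AcOH (THF, 0 °C) removes both aryl silyl ethers and comes back to the route at 22.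

**Further compounds**
F1 | step 1 | α-lithio 2-[2-(phenylsulfonyl)ethyl]-1,3-dioxolane | [Li]C(CC1OCCO1)S(=O)(=O)c1ccccc1
F2 | step 1 | 2-[(4E)-5,9-dimethyl-2-(phenylsulfonyl)deca-4,8-dien-1-yl]-1,3-dioxolane (racemic at the sulfone carbon) | CC(C)=CCC/C(C)=C/CC(CC1OCCO1)S(=O)(=O)c1ccccc1
F3 | step 8 | 1-[2,5-bis(allyloxy)phenyl]ethan-1-one | CC(=O)c1cc(OCC=C)ccc1OCC=C
F4 | step 8 | 1-[2,5-bis(allyloxy)phenyl]-2-bromoethan-1-one | BrCC(=O)c1cc(OCC=C)ccc1OCC=C
F5 | step 8 | (4R)-4-benzyl-3-[(2S,5E)-2-{2-[2,5-bis(allyloxy)phenyl]-2-oxoethyl}-6,10-dimethylundeca-5,9-dienoyl]-1,3-oxazolidin-2-one | CC(C)=CCC/C(C)=C/CC[C@@H](CC(=O)c1cc(OCC=C)ccc1OCC=C)C(=O)N1[C@H](Cc2ccccc2)COC1=O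
F6 | step 8 | lithium (2S,5E)-2-{2-[2,5-bis(allyloxy)phenyl]-2-oxoethyl}-6,10-dimethylundeca-5,9-dieneperoxoate | CC(C)=CCC/C(C)=C/CC[C@@H](CC(=O)c1cc(OCC=C)ccc1OCC=C)C(=O)O[O-].[Li+]
F7 | step 9 | allyl 2,5-dihydroxybenzoate | C=CCOC(=O)c1cc(O)ccc1O
F8 | step 9 | allyl 2,5-bis(tert-butyldimethylsilyloxy)benzoate | C=CCOC(=O)c1cc(O[Si](C)(C)C(C)(C)C)ccc1O[Si](C)(C)C(C)(C)C
F9 | step 9 | (2S,5E)-2-{1-(allyloxy)-3-[2,5-bis(tert-butyldimethylsilyloxy)phenyl]-1,3-dioxopropan-2-yl}-6,10-dimethylundeca-5,9-dienoic acid (epimer mixture at the keto ester carbon) | CC(C)=CCC/C(C)=C/CC[C@@H](C(C(=O)OCC=C)C(=O)c1cc(O[Si](C)(C)C(C)(C)C)ccc1O[Si](C)(C)C(C)(C)C)C(=O)O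
F10 | step 9 | (2S,5E)-2-{2-[2,5-bis(tert-butyldimethylsilyloxy)phenyl]-1-carboxy-2-oxoethyl}-6,10-dimethylundeca-5,9-dienoic acid | CC(C)=CCC/C(C)=C/CC[C@@H](C(C(=O)O)C(=O)c1cc(O[Si](C)(C)C(C)(C)C)ccc1O[Si](C)(C)C(C)(C)C)C(=O)O
F11 | step 9 | (2S,5E)-2-{2-[2,5-bis(tert-butyldimethylsilyloxy)phenyl]-2-oxoethyl}-6,10-dimethylundeca-5,9-dienoic acid | CC(C)=CCC/C(C)=C/CC[C@@H](CC(=O)c1cc(O[Si](C)(C)C(C)(C)C)ccc1O[Si](C)(C)C(C)(C)C)C(=O)O
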